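**Plan**

1. Retrosynthetic cuts, in order: the pyranone ring at O1–C2 and C4–C4a (ortho-iodophenol + aryl acetylene + CO); the C–H bond at the cyclohexane CH; the cyclohexane ring bond CH–C(CH3)2; the aryl–C(sp) bond to a linear C10 enynol.
2. Enabling feature: the terpenoid half is linalool folded onto itself. Cyclohexane C2 (C–OH, CH3) is a tertiary propargylic carbinol, C1 (CH) and the benzylic CH2 are the two alkyne carbons, and C6 (C(CH3)2) is the tertiary radical of a prenyl terminus; the tether between them makes the closure 6-exo.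
3. Forward order: aryl iodide 4 + (S)-dehydrolinalool 10 → aryl enynol 11 → cyclohexane ring by hydrogen-atom-transfer radical cyclisation (14) → saturated side chain (15) → pyranone ring last (22) → debenzylation (23).
4. Stereochemistry: C2 comes from Sharpless epoxidation of geraniol and is carried through an epoxy chloride → alkynol fragmentation that never breaks its C–O bond. C1 comes from hydroxyl-directed hydrogenation of the exocyclic alkene, which is locked between two quaternary carbons and is E/Z-convergent.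
5. 6- versus 8-substitution: the side chain enters between the two benzyloxy groups of symmetrical 3,5-bis(benzyloxy)phenol; the pyranone is later built on the remaining phenol oxygen and either of its two equivalent ortho carbons.

Key step: step 7

Remark: the descriptors of the target correspond to (1S,2S) on the cyclohexyl unit, i.e. tertiary OH and benzylic CH2 trans; the (S)-carbinol of 10 maps onto C2 without change of descriptor.

**Step 1**
Reactants: 1 3,5-bis(benzyloxy)phenol
Product: 2 [3,5-bis(benzyloxy)phenoxy]tri(propan-2-yl)silane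
Conditions: TIPSCl, imidazole, DMF, rt
Reagents that add atoms: triisopropylsilyl chloride, CC(C)[Si](Cl)(C(C)C)C(C)C
Why: Phenol silylation; the bulky, non-coordinating OTIPS group shields its two flanking ring positions and leaves the site between the benzyloxy groups as the only doubly activated one.

**Step 2**
Reactants: 2 [3,5-bis(benzyloxy)phenoxy]tri(propan-2-yl)silane
Product: 4 [3,5-bis(benzyloxy)-4-iodophenoxy]tri(propan-2-yl)silane, via aryllithium 3 (not isolated)
Conditions: n-BuLi, THF, 0 °C; then I2, −78 °C → rt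
Reagents that add atoms: iodine, II
Why: Directed ortho-metalation at the carbon flanked by two coordinating benzyloxy groups, followed by iodinolysis of the aryllithium.

**Step 3**
Reactants: 5 geraniol
Product: 6 (2S,3S)-2,3-epoxygeraniol
Conditions: Ti(OiPr)4 (cat.), L-(+)-diethyl tartrate (cat.), t-BuOOH, 4 Å MS, CH2Cl2, −20 °C
Reagents that add atoms: tert-butyl hydroperoxide, CC(C)(C)OO
Why: Sharpless asymmetric epoxidation; the L-(+)-tartrate ligand should give the (2S,3S)-epoxide, whose quaternary C3–O centre becomes the tertiary carbinol of the target.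

**Step 4**
Reactants: 6 (2S,3S)-2,3-epoxygeraniol
Product: 7 (2S,3R)-3-(chloromethyl)-2-methyl-2-(4-methylpent-3-en-1-yl)oxirane
Conditions: PPh3, CCl4, NaHCO3, reflux
Reagents that add atoms: carbon tetrachloride, ClC(Cl)(Cl)Cl
Why: Appel chlorination of the primary alcohol under neutral conditions, with the epoxide and its two stereocentres untouched (the descriptor at the CH changes only by priority).

**Step 5**
Reactants: 7 (2S,3R)-3-(chloromethyl)-2-methyl-2-(4-methylpent-3-en-1-yl)oxirane
Product: 10 (3S)-3,7-dimethyloct-6-en-1-yn-3-ol, via chlorovinyl alkoxide 8 (not isolated), via dilithio alkynyl alkoxide 9 (not isolated)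
Conditions: n-BuLi (3.2 equiv), THF, −40 → 0 °C; then H2O
Reagents that add atoms: none
Why: Base-induced fragmentation of a 2,3-epoxy chloride to a propargylic alcohol (α-deprotonation with epoxide opening, then dehydrochlorination); the tertiary C–O bond is never broken, so the (S) configuration is retained.

**Step 6**
Reactants: 4 [3,5-bis(benzyloxy)-4-iodophenoxy]tri(propan-2-yl)silane; 10 (3S)-3,7-dimethyloct-6-en-1-yn-3-ol
Product: 11 (3S)-1-[2,6-bis(benzyloxy)-4-(triisopropylsilyloxy)phenyl]-3,7-dimethyloct-6-en-1-yn-3-ol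
Conditions: PdCl2(PPh3)2 (5 mol%), CuI (10 mol%), Et3N/DMF, 65 °C
Reagents that add atoms: none
Why: Sonogashira coupling of an aryl iodide with a terminal tertiary propargylic alcohol; heating should offset the two ortho substituents.

**Step 7**
Reactants: 11 (3S)-1-[2,6-bis(benzyloxy)-4-(triisopropylsilyloxy)phenyl]-3,7-dimethyloct-6-en-1-yn-3-ol
Product: 14 (1S)-2-{[2,6-bis(benzyloxy)-4-(triisopropylsilyloxy)phenyl]methylidene}-1,3,3-trimethylcyclohexan-1-ol (E/Z mixture), via tertiary alkyl radical 12 (not isolated), via vinyl radical 13 (not isolated)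
Conditions: Fe(acac)3 (2.0 equiv), PhSiH3 (2.5 equiv), degassed EtOH (0.02 M), 60 °C
Reagents that add atoms: none
Why: Proposed new method: an iron hydride formed from Fe(acac)3 and PhSiH3 transfers a hydrogen atom to the only C=C bond of 11 (Markovnikov) to give tertiary radical 12, which adds to the proximal alkyne carbon and forms the C(CH3)2–C(sp2) bond between two fully substituted centres; the α-aryl vinyl radical 13 then takes a hydrogen atom from ethanol. The closest known reaction types are metal-hydride HAT-initiated (Mukaiyama-type) reductive radical cyclisations of dienes and onto electron-poor acceptors, and tin hydride-mediated 6-exo-dig closures of alkyl radicals onto aryl alkynes; an unactivated, electron-rich aryl alkyne as acceptor with H-atom termination is the untested element. The cyclohexane closes in the 6-exo-dig mode, since 7-endo-dig would place the radical on the non-benzylic carbon. No new stereocentre is formed: the (S)-carbinol is a spectator and the E/Z geometry of 14 is irrelevant because step 8 is stereoconvergent. The step needs HAT at the alkene only (alkynes are poor HAT acceptors), cyclisation faster than reduction of 12 (helped by the quaternary carbinol in the tether, aryl stabilisation of 13 and the low stationary hydride concentration), and no 1,5-hydrogen shift from the ortho OCH2Ph groups to 13 (these C–H bonds lie near the nodal plane of the aryl-conjugated radical orbital).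

**Step 8**
Reactants: 14 (1S)-2-{[2,6-bis(benzyloxy)-4-(triisopropylsilyloxy)phenyl]methylidene}-1,3,3-trimethylcyclohexan-1-ol
Product: 15 (1S,2S)-2-{[2,6-bis(benzyloxy)-4-(triisopropylsilyloxy)phenyl]methyl}-1,3,3-trimethylcyclohexan-1-ol
Conditions: [Ir(cod)(PCy3)(py)]PF6 (10 mol%), H2 (1–5 bar), CH2Cl2, rt
Reagents that add atoms: none
Why: Hydroxyl-directed homogeneous hydrogenation: iridium bound to the allylic tertiary OH delivers H2 to the alkene face syn to OH, so H at the ring carbon ends cis and the benzylic CH2 trans to OH from either alkene isomer; the alkene cannot migrate because both neighbours are quaternary.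

**Step 9**
Reactants: 15 (1S,2S)-2-{[2,6-bis(benzyloxy)-4-(triisopropylsilyloxy)phenyl]methyl}-1,3,3-trimethylcyclohexan-1-ol
Product: 16 3,5-bis(benzyloxy)-4-{[(1S,2S)-2-hydroxy-2,6,6-trimethylcyclohexyl]methyl}phenol
Conditions: TBAF, THF, 0 °C; then H2O
Reagents that add atoms: none
Why: Fluoride cleavage of the aryl silyl ether; benzyl ethers and the tertiary alcohol are inert.

**Step 10**
Reactants: 16 3,5-bis(benzyloxy)-4-{[(1S,2S)-2-hydroxy-2,6,6-trimethylcyclohexyl]methyl}phenol
Product: 17 3,5-bis(benzyloxy)-4-{[(1S,2S)-2-hydroxy-2,6,6-trimethylcyclohexyl]methyl}-2-iodophenol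
Conditions: NIS (1.0 equiv), CH2Cl2, −20 → 0 °C
Reagents that add atoms: N-iodosuccinimide, O=C1CCC(=O)N1I
Why: Electrophilic iodination of a phenol whose para position is blocked and whose two ortho positions are constitutionally equivalent, so one mono-iodide should form.

**Step 11**
Reactants: 18 3,4-bis(benzyloxy)benzaldehyde
Product: 19 1,2-bis(benzyloxy)-4-ethynylbenzene
Conditions: dimethyl (1-diazo-2-oxopropyl)phosphonate, K2CO3, MeOH, rt
Reagents that add atoms: dimethyl (1-diazo-2-oxopropyl)phosphonate, CC(=O)C(=[N+]=[N-])P(=O)(OC)OC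
Why: Seyferth–Gilbert homologation with the Ohira–Bestmann reagent converts the aldehyde into the terminal alkyne under mild base.

**Step 12**
Reactants: 17 3,5-bis(benzyloxy)-4-{[(1S,2S)-2-hydroxy-2,6,6-trimethylcyclohexyl]methyl}-2-iodophenol; 19 1,2-bis(benzyloxy)-4-ethynylbenzene
Product: 22 5,7-bis(benzyloxy)-2-[3,4-bis(benzyloxy)phenyl]-6-{[(1S,2S)-2-hydroxy-2,6,6-trimethylcyclohexyl]methyl}-4H-chromen-4-one, via hydroxyaryl ynone 20 (not isolated), via diethylamino enone 21 (not isolated)
Conditions: PdCl2(PPh3)2 (5 mol%), CO (3 bar), Et2NH/DMF, 70 °C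
Reagents that add atoms: carbon monoxide, [C-]#[O+]
Why: Carbonylative Sonogashira coupling gives ynone 20, diethylamine adds to it (21) and the phenol oxygen displaces the amine in the 6-endo sense to give the flavone and not the aurone; the ring oxygen is the one phenol flanked by H, so the side chain must end at C6.

**Step 13**
Reactants: 22 5,7-bis(benzyloxy)-2-[3,4-bis(benzyloxy)phenyl]-6-{[(1S,2S)-2-hydroxy-2,6,6-trimethylcyclohexyl]methyl}-4H-chromen-4-one
Product: 23 2-(3,4-dihydroxyphenyl)-5,7-dihydroxy-6-{[(1S,2S)-2-hydroxy-2,6,6-trimethylcyclohexyl]methyl}-4H-chromen-4-one (CNP0257603.1)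
Conditions: H2 (1 bar), 10% Pd/C, EtOAc/MeOH, rt
Reagents that add atoms: none
Why: Hydrogenolysis of the four benzyl ethers under neutral conditions, which spares the tertiary alcohol (no acid-induced cyclisation onto the neighbouring phenols) and should leave the chromone C2=C3 bond intact if stopped at full debenzylation.

**Compound list**

1 | 3,5-bis(benzyloxy)phenol | Oc1cc(OCc2ccccc2)cc(OCc2ccccc2)c1 | starting material
2 | [3,5-bis(benzyloxy)phenoxy]tri(propan-2-yl)silane | CC(C)[Si](Oc1cc(OCc2ccccc2)cc(OCc2ccccc2)c1)(C(C)C)C(C)C | intermediate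
3 | [2,6-bis(benzyloxy)-4-(triisopropylsilyloxy)phenyl]lithium | [Li]c1c(OCc2ccccc2)cc(O[Si](C(C)C)(C(C)C)C(C)C)cc1OCc1ccccc1 | intermediate
4 | [3,5-bis(benzyloxy)-4-iodophenoxy]tri(propan-2-yl)silane | Ic1c(OCc2ccccc2)cc(O[Si](C(C)C)(C(C)C)C(C)C)cc1OCc1ccccc1 | intermediate
5 | geraniol | CC(C)=CCC/C(C)=C/CO | starting material
6 | (2S,3S)-2,3-epoxygeraniol | OC[C@@H]1O[C@@]1(C)CCC=C(C)C | intermediate
7 | (2S,3R)-3-(chloromethyl)-2-methyl-2-(4-methylpent-3-en-1-yl)oxirane | ClC[C@@H]1O[C@@]1(C)CCC=C(C)C | intermediate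
8 | lithium (3S)-1-chloro-3,7-dimethylocta-1,6-dien-3-olate | CC(C)=CCC[C@](C)(O[Li])C=CCl | intermediate
9 | lithium (3S)-1-lithio-3,7-dimethyloct-6-en-1-yn-3-olate | CC(C)=CCC[C@](C)(O[Li])C#C[Li] | intermediate
10 | (3S)-3,7-dimethyloct-6-en-1-yn-3-ol | CC(C)=CCC[C@](C)(O)C#C | intermediate
11 | (3S)-1-[2,6-bis(benzyloxy)-4-(triisopropylsilyloxy)phenyl]-3,7-dimethyloct-6-en-1-yn-3-ol | CC(C)=CCC[C@](C)(O)C#Cc1c(OCc2ccccc2)cc(O[Si](C(C)C)(C(C)C)C(C)C)cc1OCc1ccccc1 | intermediate
12 | tertiary radical at C7 of 11 after hydrogen-atom addition at C6 | C[C](C)CCC[C@](C)(O)C#Cc1c(OCc2ccccc2)cc(O[Si](C(C)C)(C(C)C)C(C)C)cc1OCc1ccccc1 | intermediate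
13 | cyclised α-aryl vinyl radical (radical on the exocyclic benzylic carbon) | CC1(C)CCC[C@](C)(O)C1=[C]c1c(OCc2ccccc2)cc(O[Si](C(C)C)(C(C)C)C(C)C)cc1OCc1ccccc1 | intermediate
14 | (1S)-2-{[2,6-bis(benzyloxy)-4-(triisopropylsilyloxy)phenyl]methylidene}-1,3,3-trimethylcyclohexan-1-ol (E/Z) | CC1(C)CCC[C@](C)(O)C1=Cc1c(OCc2ccccc2)cc(O[Si](C(C)C)(C(C)C)C(C)C)cc1OCc1ccccc1 | intermediate
15 | (1S,2S)-2-{[2,6-bis(benzyloxy)-4-(triisopropylsilyloxy)phenyl]methyl}-1,3,3-trimethylcyclohexan-1-ol | CC1(C)CCC[C@](C)(O)[C@H]1Cc1c(OCc2ccccc2)cc(O[Si](C(C)C)(C(C)C)C(C)C)cc1OCc1ccccc1 | intermediate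
16 | 3,5-bis(benzyloxy)-4-{[(1S,2S)-2-hydroxy-2,6,6-trimethylcyclohexyl]methyl}phenol | CC1(C)CCC[C@](C)(O)[C@H]1Cc1c(OCc2ccccc2)cc(O)cc1OCc1ccccc1 | intermediate
17 | 3,5-bis(benzyloxy)-4-{[(1S,2S)-2-hydroxy-2,6,6-trimethylcyclohexyl]methyl}-2-iodophenol | CC1(C)CCC[C@](C)(O)[C@H]1Cc1c(OCc2ccccc2)cc(O)c(I)c1OCc1ccccc1 | intermediate
18 | 3,4-bis(benzyloxy)benzaldehyde | O=Cc1ccc(OCc2ccccc2)c(OCc2ccccc2)c1 | starting material
19 | 1,2-bis(benzyloxy)-4-ethynylbenzene | C#Cc1ccc(OCc2ccccc2)c(OCc2ccccc2)c1 | intermediate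
20 | 1-[4,6-bis(benzyloxy)-2-hydroxy-5-{[(1S,2S)-2-hydroxy-2,6,6-trimethylcyclohexyl]methyl}phenyl]-3-[3,4-bis(benzyloxy)phenyl]prop-2-yn-1-one | CC1(C)CCC[C@](C)(O)[C@H]1Cc1c(OCc2ccccc2)cc(O)c(C(=O)C#Cc2ccc(OCc3ccccc3)c(OCc3ccccc3)c2)c1OCc1ccccc1 | intermediate
21 | 3-(diethylamino) enone from addition of diethylamine to 20 | CC1(C)CCC[C@](C)(O)[C@H]1Cc1c(OCc2ccccc2)cc(O)c(C(=O)C=C(N(CC)CC)c2ccc(OCc3ccccc3)c(OCc3ccccc3)c2)c1OCc1ccccc1 | intermediate
22 | 5,7-bis(benzyloxy)-2-[3,4-bis(benzyloxy)phenyl]-6-{[(1S,2S)-2-hydroxy-2,6,6-trimethylcyclohexyl]methyl}-4H-chromen-4-one | CC1(C)CCC[C@](C)(O)[C@H]1Cc1c(OCc2ccccc2)cc2oc(-c3ccc(OCc4ccccc4)c(OCc4ccccc4)c3)cc(=O)c2c1OCc1ccccc1 | intermediate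
23 | 2-(3,4-dihydroxyphenyl)-5,7-dihydroxy-6-{[(1S,2S)-2-hydroxy-2,6,6-trimethylcyclohexyl]methyl}-4H-chromen-4-one | CC1(C)CCC[C@](C)(O)[C@H]1Cc1c(O)cc2oc(-c3ccc(O)c(O)c3)cc(=O)c2c1O | target

**Step count**

Total: 13 steps. Longest linear sequence: 10 steps (5 → 23 through steps 3, 4, 5, 6, 7, 8, 9, 10, 12, 13).

**Steps most likely to fail**

Step 7 (Proposed new method). What may go wrong: reduction of radical 12 before it cyclises (plain hydrogenation of the prenyl alkene), hydrogen-atom transfer to the alkyne, translocation of the vinyl radical to a benzylic OCH2 position, or further reduction of 14. The fallback uses known chemistry, sets out from 4 and returns at 14; it builds the ring before the aryl group is attached. Commercial β-cyclocitral is reduced (NaBH4, MeOH) to β-cyclogeraniol F1. Sharpless epoxidation with L-(+)-diethyl tartrate should give the epoxy alcohol [(1S,6S)-2,2,6-trimethyl-7-oxabicyclo[4.1.0]heptan-1-yl]methanol F2. PPh3/I2/imidazole converts it into the epoxy iodide (1R,6S)-1-(iodomethyl)-2,2,6-trimethyl-7-oxabicyclo[4.1.0]heptane F3. Zinc in refluxing ethanol opens the epoxide reductively to (1S)-1,3,3-trimethyl-2-methylidenecyclohexan-1-ol F4, which has the same (S)-carbinol. Heck arylation of F4 with 4 (Pd(OAc)2, Bu4NCl, NaHCO3, DMF, 90 °C) can eliminate only towards the benzylic carbon and should give 14. This Heck reaction is itself hindered and is the weak point of the fallback.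

Step 8. What may go wrong: the iridium catalyst cannot reach the alkene face syn to OH (no turnover), or the aryl ether oxygens compete as directing groups and hydrogen is delivered anti to OH. The fallback sets out from 2 and returns at 15; it fixes the ring CH first and the carbinol second.
- Lithiation of 2 as in step 2 and quenching with DMF gives 2,6-bis(benzyloxy)-4-(triisopropylsilyloxy)benzaldehyde F5.
- Me2CuLi addition to 3-methylcyclohex-2-en-1-one and trapping of the regiodefined enolate with F5 gives the aldol 2-{[2,6-bis(benzyloxy)-4-(triisopropylsilyloxy)phenyl](hydroxy)methyl}-3,3-dimethylcyclohexan-1-one F6.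
- MsCl/Et3N then DBU dehydrates it to the exocyclic enone 2-{[2,6-bis(benzyloxy)-4-(triisopropylsilyloxy)phenyl]methylidene}-3,3-dimethylcyclohexan-1-one F7.
- Iridium–phosphinooxazoline-catalysed asymmetric hydrogenation of the C=C bond should give (2S)-2-{[2,6-bis(benzyloxy)-4-(triisopropylsilyloxy)phenyl]methyl}-3,3-dimethylcyclohexan-1-one F8.
- Non-basic methylenation (dimethyltitanocene, toluene, 70 °C) gives the methylidene compound {3,5-bis(benzyloxy)-4-{[(1S)-2,2-dimethyl-6-methylidenecyclohexyl]methyl}phenoxy}tri(propan-2-yl)silane F9.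
- mCPBA should attack from the equatorial side, away from the axial methyl of the C(CH3)2 group, as in 8(12)-drimenes. This gives the spiro-epoxide with oxygen trans to the benzylic CH2, F10.
- LiAlH4 opens it at the CH2 terminus to give 15.

Step 12. What may go wrong: slow oxidative addition at the electron-rich, doubly ortho-oxygenated iodide, direct coupling without CO insertion followed by closure to a 2-arylbenzofuran, or 5-exo closure to the aurone. The fallback sets out from 16 and returns at 22. Magnesium-mediated ortho-formylation of 16 (MgCl2, Et3N, paraformaldehyde, MeCN, reflux) gives 4,6-bis(benzyloxy)-2-hydroxy-5-{[(1S,2S)-2-hydroxy-2,6,6-trimethylcyclohexyl]methyl}benzaldehyde F11. Addition of excess lithium acetylide of 19 (n-BuLi, THF, −78 → 0 °C) gives the propargylic alcohol 1-[4,6-bis(benzyloxy)-2-hydroxy-5-{[(1S,2S)-2-hydroxy-2,6,6-trimethylcyclohexyl]methyl}phenyl]-3-[3,4-bis(benzyloxy)phenyl]prop-2-yn-1-ol F12. MnO2 oxidises it to ynone 20, and Et2NH in EtOH closes 20 to 22 through 21.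

**Further compounds**

F1 | step 7 | β-cyclogeraniol, (2,6,6-trimethylcyclohex-1-en-1-yl)methanol | CC1=C(CO)C(C)(C)CCC1
F2 | step 7 | [(1S,6S)-2,2,6-trimethyl-7-oxabicyclo[4.1.0]heptan-1-yl]methanol | OC[C@]12O[C@@]1(C)CCCC2(C)C
F3 | step 7 | (1R,6S)-1-(iodomethyl)-2,2,6-trimethyl-7-oxabicyclo[4.1.0]heptane | IC[C@]12O[C@@]1(C)CCCC2(C)C
F4 | step 7 | (1S)-1,3,3-trimethyl-2-methylidenecyclohexan-1-ol | C=C1C(C)(C)CCC[C@]1(C)O
F5 | step 8 | 2,6-bis(benzyloxy)-4-(triisopropylsilyloxy)benzaldehyde | O=Cc1c(OCc2ccccc2)cc(O[Si](C(C)C)(C(C)C)C(C)C)cc1OCc1ccccc1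
F6 | step 8 | 2-{[2,6-bis(benzyloxy)-4-(triisopropylsilyloxy)phenyl](hydroxy)methyl}-3,3-dimethylcyclohexan-1-one (diastereomer mixture) | O=C1CCCC(C)(C)C1C(O)c1c(OCc2ccccc2)cc(O[Si](C(C)C)(C(C)C)C(C)C)cc1OCc1ccccc1
F7 | step 8 | 2-{[2,6-bis(benzyloxy)-4-(triisopropylsilyloxy)phenyl]methylidene}-3,3-dimethylcyclohexan-1-one | O=C1CCCC(C)(C)C1=Cc1c(OCc2ccccc2)cc(O[Si](C(C)C)(C(C)C)C(C)C)cc1OCc1ccccc1
F8 | step 8 | (2S)-2-{[2,6-bis(benzyloxy)-4-(triisopropylsilyloxy)phenyl]methyl}-3,3-dimethylcyclohexan-1-one | CC1(C)CCCC(=O)[C@H]1Cc1c(OCc2ccccc2)cc(O[Si](C(C)C)(C(C)C)C(C)C)cc1OCc1ccccc1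
F9 | step 8 | {3,5-bis(benzyloxy)-4-{[(1S)-2,2-dimethyl-6-methylidenecyclohexyl]methyl}phenoxy}tri(propan-2-yl)silane | CC1(C)CCCC(=C)[C@H]1Cc1c(OCc2ccccc2)cc(O[Si](C(C)C)(C(C)C)C(C)C)cc1OCc1ccccc1
F10 | step 8 | spiro-epoxide of F9 with the oxirane oxygen trans to the benzylic CH2 | CC1(C)CCC[C@]2(OC2)[C@H]1Cc1c(OCc3ccccc3)cc(O[Si](C(C)C)(C(C)C)C(C)C)cc1OCc1ccccc1
F11 | step 12 | 4,6-bis(benzyloxy)-2-hydroxy-5-{[(1S,2S)-2-hydroxy-2,6,6-trimethylcyclohexyl]methyl}benzaldehyde | CC1(C)CCC[C@](C)(O)[C@H]1Cc1c(OCc2ccccc2)cc(O)c(C=O)c1OCc1ccccc1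
F12 | step 12 | 1-[4,6-bis(benzyloxy)-2-hydroxy-5-{[(1S,2S)-2-hydroxy-2,6,6-trimethylcyclohexyl]methyl}phenyl]-3-[3,4-bis(benzyloxy)phenyl]prop-2-yn-1-ol (epimer mixture at the carbinol) | CC1(C)CCC[C@](C)(O)[C@H]1Cc1c(OCc2ccccc2)cc(O)c(C(O)C#Cc2ccc(OCc3ccccc3)c(OCc3ccccc3)c2)c1OCc1ccccc1
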